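All constants are assumed; the run is a simulation.

You cannot take more product out of this flask than the starting material you put in, so the books have two entries that must sum to the charge.

    starting material → product (k1 = 2.2 × 10⁻⁴ s⁻¹)

starting material 0.013 M; time 40 min

1. how much product there is at 40 min, in percent of the starting material charged
2. amount of product if the flask were left three thousand times as long, in percent of the starting material charged

Starting material is the limiting reagent. In each minute the step moves the same fraction of what stands in the first entry, starting material, to the second, product, so 0.013 M cancels from the percentages. Carry the lifetime τ = 75.8 min, the reciprocal of the rate constant. After a time t the first entry holds exp(−t/τ) of the charge and the second holds the rest. The entries cross at the half-life, ln(2)·τ = 52.5 min. Your 40 min comes earlier than that crossing and is 0.528 lifetimes, so my reckoning puts 59.0% in the first entry and 41.0% in the second. The step as written has no return, so over the long wait the second entry grows toward the charge.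

The forecast gave 41% (from 40% to 42%) at the asked time and 100% (from 99.5% to 100%) for the long wait, calling this “a single irreversible first-order step”.

The simulation gives 41.0% and 100%. If you stop this flask at 40.0 min, starting material is still the larger entry, 59.0% against 41.0% of product. Now take the same charge read at 60.0 min, which is 0.792 lifetimes and later than the crossing. The lifetime puts 54.7% in the product entry. In that neighbouring flask the simulation shows starting material down to 45% and product, now the larger entry, at 54.7%.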